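**Retrosynthetic overview**

Ring labels: A = guaiacyl ring of the open chain (C7′ = carbinol carbon, C8′ = aryl-bearing carbon), B = central phenol ring, C = lactone, D and E = benzene and dihydrofuran rings of the benzofuran (O1, C2, C3, C3a–C7a), F = guaiacyl ring on C2. Last disconnections: global deprotection, then the bond from lactone C3 to its benzylic CH2 by trans-selective alkylation of an (R)-β-(arylmethyl)butyrolactone carrying rings D–F with a ring A/B benzylic bromide.
Ring C comes from auxiliary-controlled benzylation of a succinate half-imide with the ring D benzylic bromide, followed by reductive lactonisation.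
Both bonds between a guaiacyl carbinol carbon and an aryl-bearing carbon (C7′–C8′ and C2–C3) come from one reaction type, the auxiliary-controlled magnesium-catalysed anti-aldol of an N-arylacetyl oxazolidinone with O-benzylvanillin. With OBn ortho to the side chain (ring B) it stops at the anti adduct; with F ortho (ring D) it runs on to ring E.
Key disconnection: ring E by a formal [3+2] annulation of the aldehyde C=O across C3 and C7a. It is possible because C7a of ring D is para to C5, the carbon that later carries the lactone methylene. Held as a methyl ester, C5 makes a C7a–F bond an SNAr acceptor, while C3 (benzylic, α to an acyl group) is a soft carbon nucleophile two atoms from C7a.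
Ring order: E (step 5), then C (step 12); rings A, B, D and F are purchased benzene rings.

Key step: step 5

Assumption: the magnesium-catalysed anti-aldol of the (S)-4-benzyl imides is taken to follow the chelated Z-enolate/boat model (aldehyde on the enolate face opposite the auxiliary benzyl group, (2R,3S) adduct); if the facial sense were opposite, the (R)-auxiliary would be used in steps 4 and 16.

**Route**

Step 1
Reactants: 1 methyl 4-fluoro-3-methoxybenzoate
Product: 2 methyl 4-fluoro-3-methoxy-5-(4,4,5,5-tetramethyl-1,3,2-dioxaborolan-2-yl)benzoate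
Conditions: [Ir(OMe)(cod)]2 (1.5 mol%), 4,4′-di-tert-butyl-2,2′-bipyridine (3 mol%), B2pin2, THF, 80 °C
Reagents that add atoms: bis(pinacolato)diboron, CC1(C)OB(OC1(C)C)B1OC(C)(C)C(C)(C)O1
Why: Iridium-catalysed aromatic C–H borylation is sterically controlled, and of the three C–H bonds only H-5 has fluorine as its sole ortho neighbour (H-2 lies between two substituents, H-6 next to the ester), so boron should enter at C5.

Step 2
Reactants: 2 methyl 4-fluoro-3-methoxy-5-(pinacolboryl)benzoate; 3 tert-butyl bromoacetate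
Product: 4 methyl 3-(2-tert-butoxy-2-oxoethyl)-4-fluoro-5-methoxybenzoate
Conditions: Pd(OAc)2 (3 mol%), P(o-tol)3 (9 mol%), K3PO4, THF/H2O, 40 °C
Reagents that add atoms: none
Why: Suzuki–Miyaura coupling of an arylboronic ester with an α-bromoacetate installs the CH2CO2t-Bu arm at the future C3a without touching the C–F bond, the tert-butyl ester being chosen so that it can be cleaved beside the methyl ester.

Step 3
Reactants: 4 methyl 3-(2-tert-butoxy-2-oxoethyl)-4-fluoro-5-methoxybenzoate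
Product: 5 2-[2-fluoro-3-methoxy-5-(methoxycarbonyl)phenyl]acetic acid
Conditions: CF3CO2H/CH2Cl2 (1:3), 23 °C
Reagents that add atoms: none
Why: Acid-mediated tert-butyl ester cleavage (E1 loss of isobutene) frees the acetic acid while the methyl benzoate and the aryl fluoride are inert.

Step 4
Reactants: 5 2-[2-fluoro-3-methoxy-5-(methoxycarbonyl)phenyl]acetic acid; 6 (S)-4-benzyl-1,3-oxazolidin-2-one
Product: 7 methyl 3-{2-[(4S)-4-benzyl-2-oxo-1,3-oxazolidin-3-yl]-2-oxoethyl}-4-fluoro-5-methoxybenzoate (ring D imide)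
Conditions: t-BuCOCl, Et3N, THF, −20 °C; then LiCl, 6, 23 °C
Reagents that add atoms: none
Why: N-Acylation of the oxazolidinone auxiliary through the mixed pivalic anhydride (LiCl/Et3N activation) is the standard entry to N-arylacetyl imides and creates no stereocentre.

Step 5
Reactants: 7 ring D imide; 8 4-(benzyloxy)-3-methoxybenzaldehyde
Product: 11 methyl (2S,3S)-3-{[(4S)-4-benzyl-2-oxo-1,3-oxazolidin-3-yl]carbonyl}-2-[4-(benzyloxy)-3-methoxyphenyl]-7-methoxy-2,3-dihydro-1-benzofuran-5-carboxylate (trans), via anti-aldol trimethylsilyl ether 9 (not isolated), via cis-dihydrobenzofuran imide 10 (not isolated)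
Conditions: MgCl2 (20 mol%), Et3N, Me3SiCl, EtOAc, 23 °C; evaporate; CsF, DMF, 23 °C; then Cs2CO3 (0.3 equiv), 45 °C
Reagents that add atoms: none
Why: Proposed new method: MgCl2/Et3N should soft-enolise imide 7 to the chelated Z-enolate, which adds to aldehyde 8 through the closed boat transition state of the magnesium-catalysed anti-aldol and is trapped as silyl ether 9 (C2–C3 bond); fluoride then frees the C2 alkoxide, which adds ipso at C7a of ring D through a Meisenheimer complex stabilised by the para methoxycarbonyl group, and the fluoride that leaves cleaves the next silyl ether (O1–C7a bond). The closest known reaction types are the magnesium-halide-catalysed direct anti-aldol of N-acyloxazolidinones with aromatic aldehydes and the fluoride-triggered desilylative SNAr etherification of ester-, nitrile- or nitro-activated aryl fluorides; their merger in one flask on an auxiliary-bearing substrate is the untested part. Ring E closes by a five-membered ipso addition–elimination at C7a (5-exo-trig). C2 (S) is fixed in the aldol by the (S)-4-benzyl auxiliary, which shields one face of the chelated enolate, and it keeps its configuration because the O1–C2 bond is never broken; C3 is first formed cis (R) and is equilibrated by Cs2CO3 through the imide enolate to the thermodynamically preferred trans (2S,3S) isomer 11. The step needs ring closure to be faster than retro-aldol, acyl transfer or β-elimination of the β-alkoxide, which the five-membered attack on a para-ester-activated C–F bond, unmasked only after the aldol reagents are removed, is expected to secure.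

Step 6
Reactants: 11 trans-dihydrobenzofuran imide
Product: 12 methyl (2S,3R)-2-[4-(benzyloxy)-3-methoxyphenyl]-3-(hydroxymethyl)-7-methoxy-2,3-dihydro-1-benzofuran-5-carboxylate
Conditions: LiBH4, MeOH (1 equiv), THF, 0 °C
Reagents that add atoms: none
Why: Reductive cleavage of the N-acyl oxazolidinone by LiBH4 (hydride adds to the exocyclic imide carbonyl much faster than to the aryl ester at 0 °C) turns the acyl carbon into the hydroxymethyl group and returns the auxiliary, after which C2 and C3 can no longer epimerise.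

Step 7
Reactants: 12 dihydrobenzofuran alcohol
Product: 13 methyl (2S,3R)-2-[4-(benzyloxy)-3-methoxyphenyl]-3-{[(tert-butyldimethylsilyl)oxy]methyl}-7-methoxy-2,3-dihydro-1-benzofuran-5-carboxylate
Conditions: t-BuMe2SiCl, imidazole, DMF, 23 °C
Reagents that add atoms: tert-butyldimethylsilyl chloride, CC(C)(C)[Si](C)(C)Cl
Why: Silyl ether formation masks the primary alcohol for the enolate chemistry ahead.

Step 8
Reactants: 13 silyl ether methyl ester
Product: 14 [(2S,3R)-2-[4-(benzyloxy)-3-methoxyphenyl]-3-{[(tert-butyldimethylsilyl)oxy]methyl}-7-methoxy-2,3-dihydro-1-benzofuran-5-yl]methanol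
Conditions: i-Bu2AlH, CH2Cl2, −78 → 0 °C; aq. KNaC4H4O6
Reagents that add atoms: none
Why: Hydride reduction of the aryl ester with i-Bu2AlH turns the former SNAr-activating group into the benzylic alcohol that becomes the methylene between rings C and D.

Step 9
Reactants: 14 benzylic alcohol
Product: 15 {[(2S,3R)-2-[4-(benzyloxy)-3-methoxyphenyl]-5-(bromomethyl)-7-methoxy-2,3-dihydro-1-benzofuran-3-yl]methoxy}(tert-butyl)dimethylsilane
Conditions: CBr4, PPh3, 2,6-lutidine, CH2Cl2, 0 °C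
Reagents that add atoms: carbon tetrabromide, BrC(Br)(Br)Br
Why: Appel bromination (displacement of the alkoxyphosphonium group by bromide) gives the electron-rich benzylic bromide under buffered, non-acidic conditions that spare the silyl ether and the benzylic C2–O1 bond.

Step 10
Reactants: 16 (R)-4-benzyl-1,3-oxazolidin-2-one; 17 methyl 4-chloro-4-oxobutanoate
Product: 18 methyl 4-[(4R)-4-benzyl-2-oxo-1,3-oxazolidin-3-yl]-4-oxobutanoate
Conditions: n-BuLi, THF, −78 °C; then 17
Reagents that add atoms: none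
Why: N-Acylation of the lithiated (R)-oxazolidinone with the acid chloride gives the succinate half-imide needed for ring C.

Step 11
Reactants: 18 succinate half-imide; 15 ring D benzylic bromide
Product: 19 methyl (3R)-4-[(4R)-4-benzyl-2-oxo-1,3-oxazolidin-3-yl]-3-{[(2S,3R)-2-[4-(benzyloxy)-3-methoxyphenyl]-3-{[(tert-butyldimethylsilyl)oxy]methyl}-7-methoxy-2,3-dihydro-1-benzofuran-5-yl]methyl}-4-oxobutanoate
Conditions: NaN(SiMe3)2, THF, −78 °C; then 15, −78 → −40 °C
Reagents that add atoms: none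
Why: Auxiliary-controlled enolate alkylation (Evans alkylation): NaN(SiMe3)2 deprotonates the more acidic imide α-CH2 and the chelated Z-enolate is benzylated on the face opposite the auxiliary benzyl group, which sets the future lactone C4 as R.

Step 12
Reactants: 19 alkylated imide
Product: 21 (4R)-4-{[(2S,3R)-2-[4-(benzyloxy)-3-methoxyphenyl]-3-{[(tert-butyldimethylsilyl)oxy]methyl}-7-methoxy-2,3-dihydro-1-benzofuran-5-yl]methyl}oxolan-2-one, via γ-hydroxy ester 20 (not isolated)
Conditions: NaBH4, THF/H2O (4:1), 0 → 23 °C; then PPTS (cat.), PhMe, 50 °C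
Reagents that add atoms: none
Why: Borohydride reduction of the imide carbonyl (NaBH4 in wet THF leaves the methyl ester) gives the γ-hydroxy ester, which closes ring C by 5-exo-trig lactonisation under mild acid without touching the stereocentre.

Step 13
Reactants: 22 methyl 3-bromo-4-hydroxy-5-methoxybenzoate
Product: 23 methyl 4-(benzyloxy)-3-bromo-5-methoxybenzoate
Conditions: BnBr, K2CO3, DMF, 50 °C
Reagents that add atoms: benzyl bromide, BrCc1ccccc1
Why: Williamson etherification protects the ring B phenol as the benzyl ether that is removed in the last step.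

Step 14
Reactants: 23 methyl 4-(benzyloxy)-3-bromo-5-methoxybenzoate; 24 (2-tert-butoxy-2-oxoethyl)zinc bromide
Product: 25 methyl 4-(benzyloxy)-3-(2-tert-butoxy-2-oxoethyl)-5-methoxybenzoate
Conditions: Pd2(dba)3 (1 mol%), XPhos (4 mol%), THF, 50 °C
Reagents that add atoms: none
Why: Palladium-catalysed Negishi-type coupling of the Reformatsky reagent (α-arylation of a zinc ester enolate) replaces bromine by the CH2CO2t-Bu arm and tolerates the methyl ester.

Step 15
Reactants: 25 methyl 4-(benzyloxy)-3-(2-tert-butoxy-2-oxoethyl)-5-methoxybenzoate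
Product: 26 2-[2-(benzyloxy)-3-methoxy-5-(methoxycarbonyl)phenyl]acetic acid
Conditions: CF3CO2H/CH2Cl2 (1:4), 0 → 23 °C
Reagents that add atoms: none
Why: Acid-mediated tert-butyl ester cleavage (E1 loss of isobutene) is selective over the methyl ester and, at this dilution and temperature, over the aryl benzyl ether.

Step 16
Reactants: 26 2-[2-(benzyloxy)-3-methoxy-5-(methoxycarbonyl)phenyl]acetic acid; 6 (S)-4-benzyl-1,3-oxazolidin-2-one
Product: 27 methyl 3-{2-[(4S)-4-benzyl-2-oxo-1,3-oxazolidin-3-yl]-2-oxoethyl}-4-(benzyloxy)-5-methoxybenzoate (ring B imide)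
Conditions: t-BuCOCl, Et3N, THF, −20 °C; then LiCl, 6, 23 °C
Reagents that add atoms: none
Why: N-Acylation of the auxiliary through the mixed pivalic anhydride, as in step 4, creates no stereocentre.

Step 17
Reactants: 27 ring B imide; 8 4-(benzyloxy)-3-methoxybenzaldehyde
Product: 29 methyl 3-{(1R,2S)-1-{[(4S)-4-benzyl-2-oxo-1,3-oxazolidin-3-yl]carbonyl}-2-[4-(benzyloxy)-3-methoxyphenyl]-2-hydroxyethyl}-4-(benzyloxy)-5-methoxybenzoate, via anti-aldol trimethylsilyl ether 28 (not isolated)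
Conditions: MgCl2 (20 mol%), Et3N, Me3SiCl, EtOAc, 23 °C; then 1 M HCl/THF, 0 °C
Reagents that add atoms: none
Why: Magnesium-halide-catalysed direct anti-aldol (soft enolisation, chelated Z-enolate, boat transition state, silyl trapping for turnover): the (S)-auxiliary directs the aldehyde to the enolate face opposite its benzyl group and should give the (2R,3S)-anti adduct, which fixes C8′ and C7′, while the ortho benzyloxy group of ring B offers no leaving group, so the adduct stays open.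

Step 18
Reactants: 29 anti-aldol adduct
Product: 30 methyl 4-(benzyloxy)-3-{(1S,2S)-1-[4-(benzyloxy)-3-methoxyphenyl]-1,3-dihydroxypropan-2-yl}-5-methoxybenzoate
Conditions: LiBH4, MeOH (1 equiv), THF, 0 °C
Reagents that add atoms: none
Why: Reductive cleavage of the β-hydroxy imide by LiBH4 at 0 °C (fast enough to avoid retro-aldol, selective over the aryl ester) gives the anti-1,3-diol, the descriptor at C8′ changing from R to S only through the change of priorities.

Step 19
Reactants: 30 anti-1,3-diol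
Product: 31 methyl 4-(benzyloxy)-3-{(1S,2S)-1-[4-(benzyloxy)-3-methoxyphenyl]-1,3-bis[(tert-butyldimethylsilyl)oxy]propan-2-yl}-5-methoxybenzoate
Conditions: t-BuMe2SiOTf, 2,6-lutidine, CH2Cl2, 0 °C
Reagents that add atoms: tert-butyldimethylsilyl trifluoromethanesulfonate, CC(C)(C)[Si](C)(C)OS(=O)(=O)C(F)(F)F
Why: Silyl ether formation with the silyl triflate and 2,6-lutidine protects both the primary and the hindered benzylic secondary alcohol.

Step 20
Reactants: 31 bis-silyl ether methyl ester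
Product: 32 [4-(benzyloxy)-3-{(1S,2S)-1-[4-(benzyloxy)-3-methoxyphenyl]-1,3-bis[(tert-butyldimethylsilyl)oxy]propan-2-yl}-5-methoxyphenyl]methanol
Conditions: i-Bu2AlH, CH2Cl2, −78 → 0 °C; aq. KNaC4H4O6
Reagents that add atoms: none
Why: Hydride reduction of the aryl ester with i-Bu2AlH gives the benzylic alcohol and leaves the silyl and benzyl ethers intact.

Step 21
Reactants: 32 ring B benzylic alcohol
Product: 33 1-(benzyloxy)-4-(bromomethyl)-2-{(1S,2S)-1-[4-(benzyloxy)-3-methoxyphenyl]-1,3-bis[(tert-butyldimethylsilyl)oxy]propan-2-yl}-6-methoxybenzene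
Conditions: CBr4, PPh3, 2,6-lutidine, CH2Cl2, 0 °C
Reagents that add atoms: carbon tetrabromide, BrC(Br)(Br)Br
Why: Appel bromination under buffered conditions gives the benzylic bromide without loss of the silyl ethers.

Step 22
Reactants: 21 (R)-β-(arylmethyl)butyrolactone; 33 ring A/B benzylic bromide
Product: 34 (3R,4R)-3-{[4-(benzyloxy)-3-{(1S,2S)-1-[4-(benzyloxy)-3-methoxyphenyl]-1,3-bis[(tert-butyldimethylsilyl)oxy]propan-2-yl}-5-methoxyphenyl]methyl}-4-{[(2S,3R)-2-[4-(benzyloxy)-3-methoxyphenyl]-3-{[(tert-butyldimethylsilyl)oxy]methyl}-7-methoxy-2,3-dihydro-1-benzofuran-5-yl]methyl}oxolan-2-one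
Conditions: LiN(SiMe3)2, THF, −78 °C; then 33, DMPU, −78 → −40 °C
Reagents that add atoms: none
Why: Alkylation of the lithium enolate of a β-substituted γ-butyrolactone occurs anti to the C4 substituent (1,2-asymmetric induction), which unites the two halves and sets lactone C3 as R (trans-3,4).

Step 23
Reactants: 34 fully protected lactone
Product: 35 (3R,4R)-3-{[4-(benzyloxy)-3-{(1S,2S)-1-[4-(benzyloxy)-3-methoxyphenyl]-1,3-dihydroxypropan-2-yl}-5-methoxyphenyl]methyl}-4-{[(2S,3R)-2-[4-(benzyloxy)-3-methoxyphenyl]-3-(hydroxymethyl)-7-methoxy-2,3-dihydro-1-benzofuran-5-yl]methyl}oxolan-2-one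
Conditions: Bu4NF, AcOH, THF, 0 → 23 °C
Reagents that add atoms: none
Why: Fluoride-mediated desilylation, buffered with AcOH so that the lactone is not exposed to free alkoxide, frees the three alcohols while the phenols remain benzylated.

Step 24
Reactants: 35 tri-O-benzyl triol
Product: 36 (3R,4R)-3-{[3-{(1S,2S)-1,3-dihydroxy-1-(4-hydroxy-3-methoxyphenyl)propan-2-yl}-4-hydroxy-5-methoxyphenyl]methyl}-4-{[(2S,3R)-2-(4-hydroxy-3-methoxyphenyl)-3-(hydroxymethyl)-7-methoxy-2,3-dihydro-1-benzofuran-5-yl]methyl}oxolan-2-one (target)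
Conditions: H2 (1 atm), Pd/C (10%), EtOAc/MeOH, 23 °C
Reagents that add atoms: none
Why: Hydrogenolysis of the three aryl benzyl ethers over Pd/C under neutral conditions should be faster than cleavage of the benzylic C7′–OH and C2–O1 bonds and gives the target.

**Compound list**

1 | methyl 4-fluoro-3-methoxybenzoate | COC(=O)c1ccc(F)c(OC)c1 | starting material
2 | methyl 4-fluoro-3-methoxy-5-(4,4,5,5-tetramethyl-1,3,2-dioxaborolan-2-yl)benzoate | COC(=O)c1cc(OC)c(F)c(c1)B1OC(C)(C)C(C)(C)O1 | intermediate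
3 | tert-butyl bromoacetate | CC(C)(C)OC(=O)CBr | starting material
4 | methyl 3-(2-tert-butoxy-2-oxoethyl)-4-fluoro-5-methoxybenzoate | COC(=O)c1cc(OC)c(F)c(c1)CC(=O)OC(C)(C)C | intermediate
5 | 2-[2-fluoro-3-methoxy-5-(methoxycarbonyl)phenyl]acetic acid | COC(=O)c1cc(OC)c(F)c(c1)CC(O)=O | intermediate
6 | (S)-4-benzyl-1,3-oxazolidin-2-one | O=C1OC[C@H](Cc2ccccc2)N1 | starting material
7 | methyl 3-{2-[(4S)-4-benzyl-2-oxo-1,3-oxazolidin-3-yl]-2-oxoethyl}-4-fluoro-5-methoxybenzoate | COC(=O)c1cc(OC)c(F)c(c1)CC(=O)N1[C@@H](Cc2ccccc2)COC1=O | intermediate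
8 | 4-(benzyloxy)-3-methoxybenzaldehyde | COc1cc(C=O)ccc1OCc1ccccc1 | starting material
9 | methyl 3-{(1R,2S)-1-{[(4S)-4-benzyl-2-oxo-1,3-oxazolidin-3-yl]carbonyl}-2-[4-(benzyloxy)-3-methoxyphenyl]-2-[(trimethylsilyl)oxy]ethyl}-4-fluoro-5-methoxybenzoate | COC(=O)c1cc(OC)c(F)c(c1)[C@@H](C(=O)N1[C@@H](Cc2ccccc2)COC1=O)[C@@H](c1ccc(OCc2ccccc2)c(OC)c1)O[Si](C)(C)C | intermediate
10 | methyl (2S,3R)-3-{[(4S)-4-benzyl-2-oxo-1,3-oxazolidin-3-yl]carbonyl}-2-[4-(benzyloxy)-3-methoxyphenyl]-7-methoxy-2,3-dihydro-1-benzofuran-5-carboxylate (cis) | COC(=O)c1cc(OC)c2c(c1)[C@@H](C(=O)N1[C@@H](Cc3ccccc3)COC1=O)[C@@H](c1ccc(OCc3ccccc3)c(OC)c1)O2 | intermediate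
11 | methyl (2S,3S)-3-{[(4S)-4-benzyl-2-oxo-1,3-oxazolidin-3-yl]carbonyl}-2-[4-(benzyloxy)-3-methoxyphenyl]-7-methoxy-2,3-dihydro-1-benzofuran-5-carboxylate (trans) | COC(=O)c1cc(OC)c2c(c1)[C@H](C(=O)N1[C@@H](Cc3ccccc3)COC1=O)[C@@H](c1ccc(OCc3ccccc3)c(OC)c1)O2 | intermediate
12 | methyl (2S,3R)-2-[4-(benzyloxy)-3-methoxyphenyl]-3-(hydroxymethyl)-7-methoxy-2,3-dihydro-1-benzofuran-5-carboxylate | COC(=O)c1cc(OC)c2c(c1)[C@H](CO)[C@@H](c1ccc(OCc3ccccc3)c(OC)c1)O2 | intermediate
13 | methyl (2S,3R)-2-[4-(benzyloxy)-3-methoxyphenyl]-3-{[(tert-butyldimethylsilyl)oxy]methyl}-7-methoxy-2,3-dihydro-1-benzofuran-5-carboxylate | COC(=O)c1cc(OC)c2c(c1)[C@H](CO[Si](C)(C)C(C)(C)C)[C@@H](c1ccc(OCc3ccccc3)c(OC)c1)O2 | intermediate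
14 | [(2S,3R)-2-[4-(benzyloxy)-3-methoxyphenyl]-3-{[(tert-butyldimethylsilyl)oxy]methyl}-7-methoxy-2,3-dihydro-1-benzofuran-5-yl]methanol | OCc1cc(OC)c2c(c1)[C@H](CO[Si](C)(C)C(C)(C)C)[C@@H](c1ccc(OCc3ccccc3)c(OC)c1)O2 | intermediate
15 | {[(2S,3R)-2-[4-(benzyloxy)-3-methoxyphenyl]-5-(bromomethyl)-7-methoxy-2,3-dihydro-1-benzofuran-3-yl]methoxy}(tert-butyl)dimethylsilane | BrCc1cc(OC)c2c(c1)[C@H](CO[Si](C)(C)C(C)(C)C)[C@@H](c1ccc(OCc3ccccc3)c(OC)c1)O2 | intermediate
16 | (R)-4-benzyl-1,3-oxazolidin-2-one | O=C1OC[C@@H](Cc2ccccc2)N1 | starting material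
17 | methyl 4-chloro-4-oxobutanoate | COC(=O)CCC(Cl)=O | starting material
18 | methyl 4-[(4R)-4-benzyl-2-oxo-1,3-oxazolidin-3-yl]-4-oxobutanoate | COC(=O)CCC(=O)N1[C@H](Cc2ccccc2)COC1=O | intermediate
19 | methyl (3R)-4-[(4R)-4-benzyl-2-oxo-1,3-oxazolidin-3-yl]-3-{[(2S,3R)-2-[4-(benzyloxy)-3-methoxyphenyl]-3-{[(tert-butyldimethylsilyl)oxy]methyl}-7-methoxy-2,3-dihydro-1-benzofuran-5-yl]methyl}-4-oxobutanoate | COC(=O)C[C@H](C(=O)N1[C@H](Cc2ccccc2)COC1=O)Cc1cc(OC)c2c(c1)[C@H](CO[Si](C)(C)C(C)(C)C)[C@@H](c1ccc(OCc3ccccc3)c(OC)c1)O2 | intermediate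
20 | methyl (3R)-4-hydroxy-3-{[(2S,3R)-2-[4-(benzyloxy)-3-methoxyphenyl]-3-{[(tert-butyldimethylsilyl)oxy]methyl}-7-methoxy-2,3-dihydro-1-benzofuran-5-yl]methyl}butanoate | COC(=O)C[C@H](CO)Cc1cc(OC)c2c(c1)[C@H](CO[Si](C)(C)C(C)(C)C)[C@@H](c1ccc(OCc3ccccc3)c(OC)c1)O2 | intermediate
21 | (4R)-4-{[(2S,3R)-2-[4-(benzyloxy)-3-methoxyphenyl]-3-{[(tert-butyldimethylsilyl)oxy]methyl}-7-methoxy-2,3-dihydro-1-benzofuran-5-yl]methyl}oxolan-2-one | O=C1C[C@H](CO1)Cc1cc(OC)c2c(c1)[C@H](CO[Si](C)(C)C(C)(C)C)[C@@H](c1ccc(OCc3ccccc3)c(OC)c1)O2 | intermediate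
22 | methyl 3-bromo-4-hydroxy-5-methoxybenzoate | COC(=O)c1cc(Br)c(O)c(OC)c1 | starting material
23 | methyl 4-(benzyloxy)-3-bromo-5-methoxybenzoate | COC(=O)c1cc(Br)c(OCc2ccccc2)c(OC)c1 | intermediate
24 | (2-tert-butoxy-2-oxoethyl)zinc bromide | CC(C)(C)OC(=O)C[Zn]Br | starting material
25 | methyl 4-(benzyloxy)-3-(2-tert-butoxy-2-oxoethyl)-5-methoxybenzoate | COC(=O)c1cc(OC)c(OCc2ccccc2)c(c1)CC(=O)OC(C)(C)C | intermediate
26 | 2-[2-(benzyloxy)-3-methoxy-5-(methoxycarbonyl)phenyl]acetic acid | COC(=O)c1cc(OC)c(OCc2ccccc2)c(c1)CC(O)=O | intermediate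
27 | methyl 3-{2-[(4S)-4-benzyl-2-oxo-1,3-oxazolidin-3-yl]-2-oxoethyl}-4-(benzyloxy)-5-methoxybenzoate | COC(=O)c1cc(OC)c(OCc2ccccc2)c(c1)CC(=O)N1[C@@H](Cc2ccccc2)COC1=O | intermediate
28 | methyl 3-{(1R,2S)-1-{[(4S)-4-benzyl-2-oxo-1,3-oxazolidin-3-yl]carbonyl}-2-[4-(benzyloxy)-3-methoxyphenyl]-2-[(trimethylsilyl)oxy]ethyl}-4-(benzyloxy)-5-methoxybenzoate | COC(=O)c1cc(OC)c(OCc2ccccc2)c(c1)[C@@H](C(=O)N1[C@@H](Cc2ccccc2)COC1=O)[C@@H](c1ccc(OCc2ccccc2)c(OC)c1)O[Si](C)(C)C | intermediate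
29 | methyl 3-{(1R,2S)-1-{[(4S)-4-benzyl-2-oxo-1,3-oxazolidin-3-yl]carbonyl}-2-[4-(benzyloxy)-3-methoxyphenyl]-2-hydroxyethyl}-4-(benzyloxy)-5-methoxybenzoate | COC(=O)c1cc(OC)c(OCc2ccccc2)c(c1)[C@@H](C(=O)N1[C@@H](Cc2ccccc2)COC1=O)[C@@H](c1ccc(OCc2ccccc2)c(OC)c1)O | intermediate
30 | methyl 4-(benzyloxy)-3-{(1S,2S)-1-[4-(benzyloxy)-3-methoxyphenyl]-1,3-dihydroxypropan-2-yl}-5-methoxybenzoate | COC(=O)c1cc(OC)c(OCc2ccccc2)c(c1)[C@@H](CO)[C@@H](c1ccc(OCc2ccccc2)c(OC)c1)O | intermediate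
31 | methyl 4-(benzyloxy)-3-{(1S,2S)-1-[4-(benzyloxy)-3-methoxyphenyl]-1,3-bis[(tert-butyldimethylsilyl)oxy]propan-2-yl}-5-methoxybenzoate | COC(=O)c1cc(OC)c(OCc2ccccc2)c(c1)[C@@H](CO[Si](C)(C)C(C)(C)C)[C@@H](c1ccc(OCc2ccccc2)c(OC)c1)O[Si](C)(C)C(C)(C)C | intermediate
32 | [4-(benzyloxy)-3-{(1S,2S)-1-[4-(benzyloxy)-3-methoxyphenyl]-1,3-bis[(tert-butyldimethylsilyl)oxy]propan-2-yl}-5-methoxyphenyl]methanol | OCc1cc(OC)c(OCc2ccccc2)c(c1)[C@@H](CO[Si](C)(C)C(C)(C)C)[C@@H](c1ccc(OCc2ccccc2)c(OC)c1)O[Si](C)(C)C(C)(C)C | intermediate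
33 | 1-(benzyloxy)-4-(bromomethyl)-2-{(1S,2S)-1-[4-(benzyloxy)-3-methoxyphenyl]-1,3-bis[(tert-butyldimethylsilyl)oxy]propan-2-yl}-6-methoxybenzene | BrCc1cc(OC)c(OCc2ccccc2)c(c1)[C@@H](CO[Si](C)(C)C(C)(C)C)[C@@H](c1ccc(OCc2ccccc2)c(OC)c1)O[Si](C)(C)C(C)(C)C | intermediate
34 | tris-silyl, tri-O-benzyl ether of the target: (3R,4R)-3-{[4-(benzyloxy)-3-{(1S,2S)-1-[4-(benzyloxy)-3-methoxyphenyl]-1,3-bis[(tert-butyldimethylsilyl)oxy]propan-2-yl}-5-methoxyphenyl]methyl}-4-{[(2S,3R)-2-[4-(benzyloxy)-3-methoxyphenyl]-3-{[(tert-butyldimethylsilyl)oxy]methyl}-7-methoxy-2,3-dihydro-1-benzofuran-5-yl]methyl}oxolan-2-one | COc1cc([C@@H](O[Si](C)(C)C(C)(C)C)[C@H](CO[Si](C)(C)C(C)(C)C)c2cc(C[C@H]3C(=O)OC[C@@H]3Cc3cc(OC)c4c(c3)[C@H](CO[Si](C)(C)C(C)(C)C)[C@@H](c3ccc(OCc5ccccc5)c(OC)c3)O4)cc(OC)c2OCc2ccccc2)ccc1OCc1ccccc1 | intermediate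
35 | tri-O-benzyl ether of the target: (3R,4R)-3-{[4-(benzyloxy)-3-{(1S,2S)-1-[4-(benzyloxy)-3-methoxyphenyl]-1,3-dihydroxypropan-2-yl}-5-methoxyphenyl]methyl}-4-{[(2S,3R)-2-[4-(benzyloxy)-3-methoxyphenyl]-3-(hydroxymethyl)-7-methoxy-2,3-dihydro-1-benzofuran-5-yl]methyl}oxolan-2-one | COc1cc([C@@H](O)[C@H](CO)c2cc(C[C@H]3C(=O)OC[C@@H]3Cc3cc(OC)c4c(c3)[C@H](CO)[C@@H](c3ccc(OCc5ccccc5)c(OC)c3)O4)cc(OC)c2OCc2ccccc2)ccc1OCc1ccccc1 | intermediate
36 | (3R,4R)-3-{[3-{(1S,2S)-1,3-dihydroxy-1-(4-hydroxy-3-methoxyphenyl)propan-2-yl}-4-hydroxy-5-methoxyphenyl]methyl}-4-{[(2S,3R)-2-(4-hydroxy-3-methoxyphenyl)-3-(hydroxymethyl)-7-methoxy-2,3-dihydro-1-benzofuran-5-yl]methyl}oxolan-2-one | COc1cc([C@@H](O)[C@H](CO)c2cc(C[C@H]3C(=O)OC[C@@H]3Cc3cc(OC)c4c(c3)[C@H](CO)[C@@H](c3ccc(O)c(OC)c3)O4)cc(OC)c2O)ccc1O | target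

**Step count and risks**

Total step count: 24. Longest linear sequence: 14 steps (steps 1–9, 11, 12, 22, 23, 24).

Step 5 (proposed new method). What may go wrong: after desilylation the β-alkoxide may undergo retro-aldol cleavage, acyl transfer to the oxazolidinone carbonyl or β-elimination faster than it closes onto C7a. That would erode the configuration at C2 or consume the imide, and the cis-to-trans equilibration at C3 may stay incomplete. The fallback uses known reactions only and sets out from imide 7. An Evans syn-aldol through the dibutylboron enolate (Bu2BOTf, i-Pr2NEt, CH2Cl2, −78 °C, then 8, oxidative work-up) would set both centres kinetically and give methyl 3-{(1S,2S)-1-{[(4S)-4-benzyl-2-oxo-1,3-oxazolidin-3-yl]carbonyl}-2-[4-(benzyloxy)-3-methoxyphenyl]-2-hydroxyethyl}-4-fluoro-5-methoxybenzoate F1. LiBH4 would cleave the auxiliary to methyl 3-{(1S,2R)-1-[4-(benzyloxy)-3-methoxyphenyl]-1,3-dihydroxypropan-2-yl}-4-fluoro-5-methoxybenzoate F2. t-BuMe2SiCl/imidazole would silylate the primary hydroxyl to give methyl 3-{(1S,2R)-1-[4-(benzyloxy)-3-methoxyphenyl]-3-[(tert-butyldimethylsilyl)oxy]-1-hydroxypropan-2-yl}-4-fluoro-5-methoxybenzoate F3. KN(SiMe3)2 in THF/DMF would then close ring E by intramolecular SNAr of the secondary alkoxide at the alcohol oxidation level, where retro-aldol and epimerisation are impossible. The syn geometry and retention at C2 should give the trans ring directly, and the route is rejoined at silyl ether 13.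

Step 17. What may go wrong: re-enolisation of the acidic α-aryl centre by Et3N at 23 °C (epimerisation at C8′) and weaker facial control for an α-aryl enolate, that is, loss of anti selectivity. The fallback sets out from imide 27. Its dibutylboron enolate (Bu2BOTf, i-Pr2NEt, CH2Cl2, −78 °C) would be added to aldehyde 8 pre-complexed with Et2AlCl. This Lewis-acid-mediated aldol runs through an open transition state on the same (chelated) enolate face, is anti-selective, and works at −78 °C with a stoichiometric, non-equilibrating enolate. After oxidative work-up it returns to the route at alcohol 29; no new compound is formed on this way (F0).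

Step 24. What may go wrong: over-reduction, that is, hydrogenolysis of the benzylic C7′–O bond (a 4-hydroxybenzylic alcohol once ring A is debenzylated) or of the benzylic C2–O1 bond of ring E. The fallback inverts the order of the last two operations and sets out from 34. Hydrogenolysis (H2, Pd/C, EtOAc) with the benzylic alcohol still masked as its silyl ether would give (3R,4R)-3-{[3-{(1S,2S)-1,3-bis[(tert-butyldimethylsilyl)oxy]-1-(4-hydroxy-3-methoxyphenyl)propan-2-yl}-4-hydroxy-5-methoxyphenyl]methyl}-4-{[(2S,3R)-3-{[(tert-butyldimethylsilyl)oxy]methyl}-2-(4-hydroxy-3-methoxyphenyl)-7-methoxy-2,3-dihydro-1-benzofuran-5-yl]methyl}oxolan-2-one F4. Bu4NF/AcOH would then remove the three silyl groups and reach target 36.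

Further compounds
F1 | step 5 | methyl 3-{(1S,2S)-1-{[(4S)-4-benzyl-2-oxo-1,3-oxazolidin-3-yl]carbonyl}-2-[4-(benzyloxy)-3-methoxyphenyl]-2-hydroxyethyl}-4-fluoro-5-methoxybenzoate | COC(=O)c1cc(OC)c(F)c(c1)[C@H](C(=O)N1[C@@H](Cc2ccccc2)COC1=O)[C@@H](c1ccc(OCc2ccccc2)c(OC)c1)O
F2 | step 5 | methyl 3-{(1S,2R)-1-[4-(benzyloxy)-3-methoxyphenyl]-1,3-dihydroxypropan-2-yl}-4-fluoro-5-methoxybenzoate | COC(=O)c1cc(OC)c(F)c(c1)[C@H](CO)[C@@H](c1ccc(OCc2ccccc2)c(OC)c1)O
F3 | step 5 | methyl 3-{(1S,2R)-1-[4-(benzyloxy)-3-methoxyphenyl]-3-[(tert-butyldimethylsilyl)oxy]-1-hydroxypropan-2-yl}-4-fluoro-5-methoxybenzoate | COC(=O)c1cc(OC)c(F)c(c1)[C@H](CO[Si](C)(C)C(C)(C)C)[C@@H](c1ccc(OCc2ccccc2)c(OC)c1)O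
F0 | step 17 | none | none
F4 | step 24 | (3R,4R)-3-{[3-{(1S,2S)-1,3-bis[(tert-butyldimethylsilyl)oxy]-1-(4-hydroxy-3-methoxyphenyl)propan-2-yl}-4-hydroxy-5-methoxyphenyl]methyl}-4-{[(2S,3R)-3-{[(tert-butyldimethylsilyl)oxy]methyl}-2-(4-hydroxy-3-methoxyphenyl)-7-methoxy-2,3-dihydro-1-benzofuran-5-yl]methyl}oxolan-2-one | COc1cc([C@@H](O[Si](C)(C)C(C)(C)C)[C@H](CO[Si](C)(C)C(C)(C)C)c2cc(C[C@H]3C(=O)OC[C@@H]3Cc3cc(OC)c4c(c3)[C@H](CO[Si](C)(C)C(C)(C)C)[C@@H](c3ccc(O)c(OC)c3)O4)cc(OC)c2O)ccc1O
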